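**Plan**

- Retrosynthesis: the C4 oxygen is put back as a placeholder and ring A is cut at C6–C7, C4–C5 and C3a–C4 (chromium carbene benzannulation). This leads to a dihydrofuranyl methoxycarbene complex, methyl pent-4-ynoate and one CO. The carbene is cut at C7–C7a to a 2,3-dihydrofuran, whose O1–C7a bond comes from an alkynol and whose C2–C3 bond comes from an aldehyde propargylation.
- Feature used: ring A is a 1,2,3,5-tetrasubstituted benzene. C7–OMe maps onto the carbene carbon, C6–H and C5–CH2CH2CO2Me onto a terminal alkyne, C4 onto CO, and the C3a–C7a fusion onto the enol ether C=C of the dihydrofuran.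
- Forward order: aryl aldehyde plus chiral propargylic mesylate give the anti alkynol; the dihydrofuran ring closes first; C5-lithiation gives the carbene complex; ring A is annulated; the C4 hydroxyl is removed through its triflate; desilylation ends the route.
- Stereochemistry: C3 comes from (R)-glyceraldehyde acetonide through the (S)-mesylate (anti SN2' palladation, then syn SE2' addition, net inversion). C2 is set in the same step by the anti-selective cyclic transition state. Neither centre is touched afterwards.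
- Both hydroxyls are carried as triisopropylsilyl ethers because these tolerate tert-butyllithium; both are removed by fluoride in the last step.

Key step: step 9

**Route**

Step 1
Reactants: 1 syringaldehyde (4-hydroxy-3,5-dimethoxybenzaldehyde)
Product: 2 3,5-dimethoxy-4-(triisopropylsilyloxy)benzaldehyde
Conditions: TIPSCl, imidazole, DMF, rt
Reagents that add atoms: chlorotriisopropylsilane, CC(C)[Si](Cl)(C(C)C)C(C)C
Why: Imidazole-promoted O-silylation (Corey-type silyl ether formation) of the acidic para-formyl phenol should proceed despite the two flanking methoxy groups, and the bulky silyl ether is chosen because it resists tert-butyllithium in step 8 yet falls to fluoride at the end.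

Step 2
Reactants: 3 (R)-2,2-dimethyl-1,3-dioxolane-4-carbaldehyde
Product: 4 (S)-4-ethynyl-2,2-dimethyl-1,3-dioxolane
Conditions: MeC(O)C(N2)P(O)(OMe)2, K2CO3, MeOH, 0 °C → rt
Reagents that add atoms: dimethyl (1-diazo-2-oxopropyl)phosphonate, COP(=O)(OC)C(=[N+]=[N-])C(C)=O
Why: Ohira–Bestmann homologation (Seyferth–Gilbert reagent released in situ by methanolysis) turns the formyl group into a terminal alkyne under carbonate conditions mild enough for this α-alkoxy aldehyde, so the dioxolane stereocentre is unchanged in space and becomes S only through the change in substituent priorities.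

Step 3
Reactants: 4 (S)-4-ethynyl-2,2-dimethyl-1,3-dioxolane
Product: 5 (S)-but-3-yne-1,2-diol
Conditions: Dowex 50WX8 (H+ form), MeOH–H2O, rt
Reagents that add atoms: none
Why: Acid-catalysed hydrolysis of the isopropylidene acetal on a sulfonic acid resin frees the 1,2-diol without touching the alkyne or the stereocentre, and filtration plus evaporation avoids extracting the water-soluble diol.

Step 4
Reactants: 5 (S)-but-3-yne-1,2-diol
Product: 6 (S)-1-(triisopropylsilyloxy)but-3-yn-2-ol
Conditions: TIPSCl, imidazole, CH2Cl2, 0 °C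
Reagents that add atoms: chlorotriisopropylsilane, CC(C)[Si](Cl)(C(C)C)C(C)C
Why: The bulky chlorosilane silylates the primary hydroxyl far faster than the secondary propargylic one (steric discrimination in imidazole-mediated silylation), leaving the carbinol free for activation.

Step 5
Reactants: 6 (S)-1-(triisopropylsilyloxy)but-3-yn-2-ol
Product: 7 (S)-1-(triisopropylsilyloxy)but-3-yn-2-yl methanesulfonate
Conditions: MsCl, Et3N, CH2Cl2, −78 °C
Reagents that add atoms: methanesulfonyl chloride, CS(=O)(=O)Cl
Why: Sulfonylation of the secondary alcohol forms only an O–S bond, so the (S) configuration is retained, and the low temperature keeps the reactive propargylic mesylate from ionising.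

Step 6
Reactants: 7 (S)-1-(triisopropylsilyloxy)but-3-yn-2-yl methanesulfonate; 2 3,5-dimethoxy-4-(triisopropylsilyloxy)benzaldehyde
Product: 9 (1S,2R)-1-[3,5-dimethoxy-4-(triisopropylsilyloxy)phenyl]-2-[(triisopropylsilyloxy)methyl]but-3-yn-1-ol, via allenylzinc methanesulfonate 8 (not isolated)
Conditions: Pd(OAc)2 (5 mol %), PPh3 (5 mol %), Et2Zn, THF, −78 → −20 °C; aq NH4Cl
Reagents that add atoms: none
Why: In this Marshall propargylation zerovalent palladium displaces the mesylate in an anti SN2' sense, transmetalation gives the (P)-allenylzinc 8, and 8 adds to the aldehyde through a cyclic SE2' transition state on the zinc-bearing face, so the new C–C bond forms with net inversion of the mesylate carbon (2R) while the aryl group turns away from the silyloxymethyl arm to give the anti (1S) carbinol.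

Step 7
Reactants: 9 (1S,2R)-1-[3,5-dimethoxy-4-(triisopropylsilyloxy)phenyl]-2-[(triisopropylsilyloxy)methyl]but-3-yn-1-ol
Product: 10 (2S,3R)-2-[3,5-dimethoxy-4-(triisopropylsilyloxy)phenyl]-3-[(triisopropylsilyloxy)methyl]-2,3-dihydrofuran
Conditions: Mo(CO)6 (30 mol %), Et3N, Et2O, hν (350 nm), rt
Reagents that add atoms: none
Why: In the McDonald alkynol cycloisomerisation photogenerated Et3N·Mo(CO)5 converts the terminal alkyne into a molybdenum vinylidene whose electrophilic α-carbon is attacked by the hydroxyl in a 5-endo sense, and protonolysis releases the 2,3-dihydrofuran with both stereocentres untouched, the anti alkynol becoming the 2,3-trans ring.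

Step 8
Reactants: 10 (2S,3R)-2-[3,5-dimethoxy-4-(triisopropylsilyloxy)phenyl]-3-[(triisopropylsilyloxy)methyl]-2,3-dihydrofuran; 11 chromium hexacarbonyl
Product: 14 pentacarbonyl{methoxy[(2S,3R)-2-[3,5-dimethoxy-4-(triisopropylsilyloxy)phenyl]-3-[(triisopropylsilyloxy)methyl]-2,3-dihydrofuran-5-yl]methylidene}chromium, via lithiated dihydrofuran 12 (not isolated), via lithium acylchromate 13 (not isolated)
Conditions: t-BuLi, THF, −78 → 0 °C; Cr(CO)6, THF, 0 °C → rt; Me3OBF4, CH2Cl2, 0 °C
Reagents that add atoms: trimethyloxonium tetrafluoroborate, C[O+](C)C.F[B-](F)(F)F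
Why: tert-Butyllithium removes the enol ether α-hydrogen at C5 (α-lithiation of a cyclic enol ether), the vinyllithium adds to a CO ligand of Cr(CO)6 and the acylchromate is O-methylated by the Meerwein salt (Fischer carbene synthesis), with no base present once the γ-acidic carbene complex exists, so C3 should not epimerise.

Step 9
Reactants: 14 pentacarbonyl{methoxy[(2S,3R)-2-[3,5-dimethoxy-4-(triisopropylsilyloxy)phenyl]-3-[(triisopropylsilyloxy)methyl]-2,3-dihydrofuran-5-yl]methylidene}chromium; 15 methyl pent-4-ynoate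
Product: 17 methyl 3-[(2S,3R)-2-[3,5-dimethoxy-4-(triisopropylsilyloxy)phenyl]-4-hydroxy-7-methoxy-3-[(triisopropylsilyloxy)methyl]-2,3-dihydro-1-benzofuran-5-yl]propanoate, via tricarbonylchromium arene complex 16 (not isolated)
Conditions: THF, 50 °C; then air, light, Et2O, rt
Reagents that add atoms: none
Why: Thermal loss of one cis CO from 14 lets the alkyne coordinate and insert into the Cr=C bond (C6–C7), CO insertion (C4–C5) gives a chromium-bound dienylketene, and its 6π electrocyclisation forms C3a–C4 and, after tautomerisation, the ring A phenol held on Cr(CO)3 (16), which air then strips. This is the Dötz benzannulation, and its closest precedents are the annulations of 2-dihydropyranyl and 2-dihydrofuranyl methoxycarbene chromium complexes with terminal alkynes. Ring A closes by a thermally allowed disrotatory 6π electrocyclisation of the ketene carbon onto the former enol ether β-carbon (C3a), a 6-membered carbocyclisation that creates no stereocentre. C2 and C3 are spectators, since C3 is only allylic to the reacting C=C and the neutral, base-free medium avoids the γ-deprotonation that could epimerise it. The step needs regioselective alkyne insertion, and for steric reasons the unsubstituted alkyne carbon bonds to the carbene carbon, so the propanoate arm ends up at C5 next to the CO-derived C4–OH and C6 carries hydrogen. It also needs phenol formation to win over cyclopentannulation, which alkenyl(methoxy)carbene chromium complexes in THF are known to favour.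

Step 10
Reactants: 17 methyl 3-[(2S,3R)-2-[3,5-dimethoxy-4-(triisopropylsilyloxy)phenyl]-4-hydroxy-7-methoxy-3-[(triisopropylsilyloxy)methyl]-2,3-dihydro-1-benzofuran-5-yl]propanoate
Product: 18 methyl 3-[(2S,3R)-2-[3,5-dimethoxy-4-(triisopropylsilyloxy)phenyl]-7-methoxy-4-(trifluoromethylsulfonyloxy)-3-[(triisopropylsilyloxy)methyl]-2,3-dihydro-1-benzofuran-5-yl]propanoate
Conditions: Tf2O, pyridine, CH2Cl2, −20 → 0 °C
Reagents that add atoms: trifluoromethanesulfonic anhydride, O=S(=O)(OS(=O)(=O)C(F)(F)F)C(F)(F)F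
Why: Sulfonylation of the hindered but acidic C4 phenol, the only free hydroxyl in the molecule, gives the aryl triflate and so turns the surplus oxygen into a leaving group for palladium.

Step 11
Reactants: 18 methyl 3-[(2S,3R)-2-[3,5-dimethoxy-4-(triisopropylsilyloxy)phenyl]-7-methoxy-4-(trifluoromethylsulfonyloxy)-3-[(triisopropylsilyloxy)methyl]-2,3-dihydro-1-benzofuran-5-yl]propanoate
Product: 19 methyl 3-[(2S,3R)-2-[3,5-dimethoxy-4-(triisopropylsilyloxy)phenyl]-7-methoxy-3-[(triisopropylsilyloxy)methyl]-2,3-dihydro-1-benzofuran-5-yl]propanoate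
Conditions: Pd(OAc)2, Ph2P(CH2)3PPh2, HCO2H, Et3N, DMF, 80 °C
Reagents that add atoms: none
Why: In this Cacchi-type hydrogenolysis zerovalent palladium inserts into the aryl C–O bond of the triflate, formate displaces triflate and decarboxylates to a palladium hydride, and reductive elimination leaves C4–H under conditions to which the ester, the silyl ethers and the benzylic C2–O bond are inert.

Step 12
Reactants: 19 methyl 3-[(2S,3R)-2-[3,5-dimethoxy-4-(triisopropylsilyloxy)phenyl]-7-methoxy-3-[(triisopropylsilyloxy)methyl]-2,3-dihydro-1-benzofuran-5-yl]propanoate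
Product: 20 methyl 3-[(2S,3R)-2-(4-hydroxy-3,5-dimethoxyphenyl)-3-(hydroxymethyl)-7-methoxy-2,3-dihydro-1-benzofuran-5-yl]propanoate (CNP0362206.1)
Conditions: Bu4NF, AcOH, THF, 0 °C → rt
Reagents that add atoms: none
Why: Fluoride attacks silicon of both the aryl and the primary alkyl silyl ether (Si–F bond formation), and the acetic acid buffer should keep the liberated para-hydroxybenzyl ether from opening to a quinone methide and spare the methyl ester.

**Compound list**

1 | syringaldehyde | COc1cc(C=O)cc(OC)c1O | starting material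
2 | 3,5-dimethoxy-4-(triisopropylsilyloxy)benzaldehyde | COc1cc(C=O)cc(OC)c1O[Si](C(C)C)(C(C)C)C(C)C | intermediate
3 | (R)-2,2-dimethyl-1,3-dioxolane-4-carbaldehyde | O=C[C@H]1COC(C)(C)O1 | starting material
4 | (S)-4-ethynyl-2,2-dimethyl-1,3-dioxolane | C#C[C@H]1COC(C)(C)O1 | intermediate
5 | (S)-but-3-yne-1,2-diol | C#C[C@H](O)CO | intermediate
6 | (S)-1-(triisopropylsilyloxy)but-3-yn-2-ol | C#C[C@H](O)CO[Si](C(C)C)(C(C)C)C(C)C | intermediate
7 | (S)-1-(triisopropylsilyloxy)but-3-yn-2-yl methanesulfonate | C#C[C@H](OS(C)(=O)=O)CO[Si](C(C)C)(C(C)C)C(C)C | intermediate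
8 | (P)-[4-(triisopropylsilyloxy)buta-1,2-dien-1-yl]zinc methanesulfonate | CS(=O)(=O)O[Zn]C([H])=[C@@]=C([H])CO[Si](C(C)C)(C(C)C)C(C)C | intermediate
9 | (1S,2R)-1-[3,5-dimethoxy-4-(triisopropylsilyloxy)phenyl]-2-[(triisopropylsilyloxy)methyl]but-3-yn-1-ol | C#C[C@H](CO[Si](C(C)C)(C(C)C)C(C)C)[C@H](O)c1cc(OC)c(O[Si](C(C)C)(C(C)C)C(C)C)c(OC)c1 | intermediate
10 | (2S,3R)-2-[3,5-dimethoxy-4-(triisopropylsilyloxy)phenyl]-3-[(triisopropylsilyloxy)methyl]-2,3-dihydrofuran | C1=C[C@H](CO[Si](C(C)C)(C(C)C)C(C)C)[C@@H](c2cc(OC)c(O[Si](C(C)C)(C(C)C)C(C)C)c(OC)c2)O1 | intermediate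
11 | chromium hexacarbonyl | O=C=[Cr](=C=O)(=C=O)(=C=O)(=C=O)=C=O | starting material
12 | (2S,3R)-2-[3,5-dimethoxy-4-(triisopropylsilyloxy)phenyl]-5-lithio-3-[(triisopropylsilyloxy)methyl]-2,3-dihydrofuran | [Li]C1=C[C@H](CO[Si](C(C)C)(C(C)C)C(C)C)[C@@H](c2cc(OC)c(O[Si](C(C)C)(C(C)C)C(C)C)c(OC)c2)O1 | intermediate
13 | lithium pentacarbonyl{[(2S,3R)-2-[3,5-dimethoxy-4-(triisopropylsilyloxy)phenyl]-3-[(triisopropylsilyloxy)methyl]-2,3-dihydrofuran-5-yl]oxidomethylidene}chromate | [Li+].[O-]C(=[Cr](=C=O)(=C=O)(=C=O)(=C=O)=C=O)C1=C[C@H](CO[Si](C(C)C)(C(C)C)C(C)C)[C@@H](c2cc(OC)c(O[Si](C(C)C)(C(C)C)C(C)C)c(OC)c2)O1 | intermediate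
14 | pentacarbonyl{methoxy[(2S,3R)-2-[3,5-dimethoxy-4-(triisopropylsilyloxy)phenyl]-3-[(triisopropylsilyloxy)methyl]-2,3-dihydrofuran-5-yl]methylidene}chromium | COC(=[Cr](=C=O)(=C=O)(=C=O)(=C=O)=C=O)C1=C[C@H](CO[Si](C(C)C)(C(C)C)C(C)C)[C@@H](c2cc(OC)c(O[Si](C(C)C)(C(C)C)C(C)C)c(OC)c2)O1 | intermediate
15 | methyl pent-4-ynoate | C#CCCC(=O)OC | starting material
16 | tricarbonylchromium complex of 17, hexahapto-bound on ring A (either face; the Cr(CO)3 fragment is written as a separate component) | COC(=O)CCc1cc(OC)c2c(c1O)[C@H](CO[Si](C(C)C)(C(C)C)C(C)C)[C@@H](c1cc(OC)c(O[Si](C(C)C)(C(C)C)C(C)C)c(OC)c1)O2.O=C=[Cr](=C=O)=C=O | intermediate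
17 | methyl 3-[(2S,3R)-2-[3,5-dimethoxy-4-(triisopropylsilyloxy)phenyl]-4-hydroxy-7-methoxy-3-[(triisopropylsilyloxy)methyl]-2,3-dihydro-1-benzofuran-5-yl]propanoate | COC(=O)CCc1cc(OC)c2c(c1O)[C@H](CO[Si](C(C)C)(C(C)C)C(C)C)[C@@H](c1cc(OC)c(O[Si](C(C)C)(C(C)C)C(C)C)c(OC)c1)O2 | intermediate
18 | methyl 3-[(2S,3R)-2-[3,5-dimethoxy-4-(triisopropylsilyloxy)phenyl]-7-methoxy-4-(trifluoromethylsulfonyloxy)-3-[(triisopropylsilyloxy)methyl]-2,3-dihydro-1-benzofuran-5-yl]propanoate | COC(=O)CCc1cc(OC)c2c(c1OS(=O)(=O)C(F)(F)F)[C@H](CO[Si](C(C)C)(C(C)C)C(C)C)[C@@H](c1cc(OC)c(O[Si](C(C)C)(C(C)C)C(C)C)c(OC)c1)O2 | intermediate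
19 | methyl 3-[(2S,3R)-2-[3,5-dimethoxy-4-(triisopropylsilyloxy)phenyl]-7-methoxy-3-[(triisopropylsilyloxy)methyl]-2,3-dihydro-1-benzofuran-5-yl]propanoate | COC(=O)CCc1cc(OC)c2c(c1)[C@H](CO[Si](C(C)C)(C(C)C)C(C)C)[C@@H](c1cc(OC)c(O[Si](C(C)C)(C(C)C)C(C)C)c(OC)c1)O2 | intermediate
20 | methyl 3-[(2S,3R)-2-(4-hydroxy-3,5-dimethoxyphenyl)-3-(hydroxymethyl)-7-methoxy-2,3-dihydro-1-benzofuran-5-yl]propanoate | COC(=O)CCc1cc(OC)c2c(c1)[C@H](CO)[C@@H](c1cc(OC)c(O)c(OC)c1)O2 | target

**Step count and risks**

Total step count: 12. Longest linear sequence: 11 steps (3 → 20, steps 2 to 12); step 1 is the only step off this line.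

Most likely to fail, in this order:

Step 8. tert-Butyllithium may deprotonate at the benzylic C2–H or next to a methoxy group of the aryl ring instead of at the enol ether C5–H, giving mixtures of metalated species and a poor yield of the carbene complex. The fallback sets out from alkynol 9. It is cyclised under the known molybdenum-mediated cyclisation–stannylation conditions for but-3-yn-1-ols (Mo(CO)6, Et3N, Et2O, hν, with Bu3SnOTf present) to give (2S,3R)-2-[3,5-dimethoxy-4-(triisopropylsilyloxy)phenyl]-5-(tributylstannyl)-3-[(triisopropylsilyloxy)methyl]-2,3-dihydrofuran F1. Tin–lithium exchange with n-BuLi in THF at −78 °C should then place lithium at C5 only and so deliver 12, from which Cr(CO)6 and Me3OBF4 lead to 14 as before.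

Step 9. The free C4 phenol may close onto the neighbouring ester arm, and the electron-rich hydroquinone monoether may be oxidised during demetalation and chromatography, so that 17 is lost or obtained as a mixture. The fallback sets out from 14 and 15 under the same annulation conditions. The crude demetalated product is driven fully to the lactone with pyridinium p-toluenesulfonate in warm toluene and isolated as (8S,9R)-8-[3,5-dimethoxy-4-(triisopropylsilyloxy)phenyl]-6-methoxy-9-[(triisopropylsilyloxy)methyl]-3,4,8,9-tetrahydro-2H-furo[2,3-h]chromen-2-one F2, an aryl ester that is no longer oxidation-prone. NaOMe in MeOH–THF at 0 °C reopens it to the sodium phenoxide of the methyl ester, which is triflated in the same flask with PhNTf2. The route is rejoined at 18.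

Step 6. The allenylzinc may attack both faces of the aromatic aldehyde, eroding the anti selectivity at the carbinol carbon; the propargylic centre is fixed by the reagent and is not affected. The fallback sets out from 2 and 7 under the same conditions and sets the carbinol centre by inversion instead of by addition. The syn isomer (1R,2R)-1-[3,5-dimethoxy-4-(triisopropylsilyloxy)phenyl]-2-[(triisopropylsilyloxy)methyl]but-3-yn-1-ol F3 is separated and subjected to Mitsunobu esterification (4-nitrobenzoic acid, PPh3, diisopropyl azodicarboxylate, toluene, 0 °C), giving (1S,2R)-1-[3,5-dimethoxy-4-(triisopropylsilyloxy)phenyl]-2-[(triisopropylsilyloxy)methyl]but-3-yn-1-yl 4-nitrobenzoate F4. Methanolysis with K2CO3 in MeOH then returns the material as 9.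

Further compounds
F1 | step 8 | (2S,3R)-2-[3,5-dimethoxy-4-(triisopropylsilyloxy)phenyl]-5-(tributylstannyl)-3-[(triisopropylsilyloxy)methyl]-2,3-dihydrofuran | CCCC[Sn](CCCC)(CCCC)C1=C[C@H](CO[Si](C(C)C)(C(C)C)C(C)C)[C@@H](c2cc(OC)c(O[Si](C(C)C)(C(C)C)C(C)C)c(OC)c2)O1
F2 | step 9 | (8S,9R)-8-[3,5-dimethoxy-4-(triisopropylsilyloxy)phenyl]-6-methoxy-9-[(triisopropylsilyloxy)methyl]-3,4,8,9-tetrahydro-2H-furo[2,3-h]chromen-2-one | O=C3CCc1cc(OC)c2c(c1O3)[C@H](CO[Si](C(C)C)(C(C)C)C(C)C)[C@@H](c1cc(OC)c(O[Si](C(C)C)(C(C)C)C(C)C)c(OC)c1)O2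
F3 | step 6 | (1R,2R)-1-[3,5-dimethoxy-4-(triisopropylsilyloxy)phenyl]-2-[(triisopropylsilyloxy)methyl]but-3-yn-1-ol | C#C[C@H](CO[Si](C(C)C)(C(C)C)C(C)C)[C@@H](O)c1cc(OC)c(O[Si](C(C)C)(C(C)C)C(C)C)c(OC)c1
F4 | step 6 | (1S,2R)-1-[3,5-dimethoxy-4-(triisopropylsilyloxy)phenyl]-2-[(triisopropylsilyloxy)methyl]but-3-yn-1-yl 4-nitrobenzoate | C#C[C@H](CO[Si](C(C)C)(C(C)C)C(C)C)[C@H](OC(=O)c1ccc(cc1)[N+](=O)[O-])c1cc(OC)c(O[Si](C(C)C)(C(C)C)C(C)C)c(OC)c1
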